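The methylene bridge is disconnected to give two benzophenones. The A–B half is built by inserting 3-benzyloxy-5-methoxybenzyne into the C–OH bond of dibenzyl orsellinic acid. This exploits the ring A carbon that carries the ketone carbon to ring B and sits between two oxygen-bearing ring A carbons. One operation forms the ring A C–O bond and the ring A C–C(=O) bond, and leaves free only the ring A hydroxyl next to the future CH2 carbon. The precursors are silyl triflate 9 (trimethylsilyl between benzyloxy and triflate, made through base-labile carbamates so that the aryl–silicon bond never meets acid) and acid 12.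

Key step: step 8

Assumption: 2,4-dihydroxy-6-methylbenzaldehyde (19) is taken as purchasable; ring A carries the CH2 and the 2,4-dihydroxy-6-methylbenzoyl ring B, ring A′ carries the 4-hydroxy-2-methoxy-6-methylbenzoyl ring B′; the target is achiral and the only stereocentre on the route (carbinol 23) is racemic and is oxidised away.

Step 1
Reactants: 1 5-methoxyresorcinol
Product: 2 5-methoxy-1,3-phenylene bis(isopropylcarbamate)
Conditions: i-PrNCO (2.5 equiv), Et3N (0.3 equiv), CH2Cl2, rt
Reagents that add atoms: isopropyl isocyanate, CC(C)N=C=O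
Why: Base-catalysed addition of both phenols to the isocyanate (O-carbamoylation) should give the biscarbamate, whose carbamoyloxy groups are strong ortho-directing groups that can later be removed with amine base alone.

Step 2
Reactants: 2 5-methoxy-1,3-phenylene bis(isopropylcarbamate)
Product: 6 5-methoxy-2-(trimethylsilyl)-1,3-phenylene bis(isopropylcarbamate), via N,N′-disilyl biscarbamate 3 (not isolated), via aryllithium 4 (not isolated), via trisilyl biscarbamate 5 (not isolated)
Conditions: TMSOTf (2.3 equiv), TMEDA (2.4 equiv), Et2O, 0 °C to rt; n-BuLi (1.5 equiv), TMEDA (1.5 equiv), −78 °C; TMSCl (4 equiv), −78 °C to rt; aq. NaHCO3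
Reagents that add atoms: chlorotrimethylsilane, C[Si](C)(C)Cl
Why: Snieckus–Hoppe directed ortho-metalation, in which in situ N-silylation masks both N–H bonds, n-BuLi/TMEDA removes the C2 proton flanked by the two carbamoyloxy groups (doubly coordinated, most acidic), the low temperature suppresses the anionic Fries shift, TMSCl traps the aryllithium and the N–Si bonds hydrolyse on work-up.

Step 3
Reactants: 6 5-methoxy-2-(trimethylsilyl)-1,3-phenylene bis(isopropylcarbamate)
Product: 7 5-methoxy-2-(trimethylsilyl)benzene-1,3-diol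
Conditions: Et2NH (5 equiv), DBU (3 equiv), MeCN, 40 °C; aq. NH4Cl; Et3N-deactivated silica
Reagents that add atoms: none
Why: E1cB cleavage of the N-monosubstituted aryl carbamates (DBU deprotonates N–H, the phenoxide leaves, diethylamine captures the carbamoyl fragment as a urea) should free both phenols without any protic acid, which would protodesilylate this 2,4,6-trioxygenated arylsilane.

Step 4
Reactants: 7 5-methoxy-2-(trimethylsilyl)benzene-1,3-diol
Product: 8 3-(benzyloxy)-5-methoxy-2-(trimethylsilyl)phenol
Conditions: BnBr (1.0 equiv), K2CO3 (1.1 equiv), acetone, rt; recovered 7 recycled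
Reagents that add atoms: benzyl bromide, BrCc1ccccc1
Why: Williamson etherification of two equivalent phenols with one equivalent of benzyl bromide should give the monoether as the main component of a statistical mixture, from which the dibenzyl ether is separated and unreacted 7 is returned to the step.

Step 5
Reactants: 8 3-(benzyloxy)-5-methoxy-2-(trimethylsilyl)phenol
Product: 9 3-(benzyloxy)-5-methoxy-2-(trimethylsilyl)phenyl trifluoromethanesulfonate
Conditions: PhNTf2 (1.2 equiv), DBU (1.3 equiv), MeCN, rt
Reagents that add atoms: N-phenylbis(trifluoromethanesulfonimide), O=S(=O)(N(c1ccccc1)S(=O)(=O)C(F)(F)F)C(F)(F)F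
Why: O-Triflation of the phenoxide with a mild triflyl donor and an amidine base uses neither fluoride nor alkoxide, so the ortho-silyl aryl triflate (Kobayashi-type aryne precursor) should not be triggered prematurely.

Step 6
Reactants: 10 methyl orsellinate
Product: 11 methyl 2,4-bis(benzyloxy)-6-methylbenzoate
Conditions: BnBr (2.5 equiv), K2CO3 (3 equiv), DMF, 60 °C
Reagents that add atoms: benzyl bromide, BrCc1ccccc1
Why: Williamson etherification, in which the hydrogen-bonded 2-OH needs excess reagent and warming in DMF while the hindered methyl ester stays untouched.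

Step 7
Reactants: 11 methyl 2,4-bis(benzyloxy)-6-methylbenzoate
Product: 12 2,4-bis(benzyloxy)-6-methylbenzoic acid
Conditions: KOH (5 equiv), DMSO/H2O (4:1), 90 °C; then aq. HCl
Reagents that add atoms: potassium hydroxide, [K+].[OH-]
Why: Saponification of the di-ortho-substituted methyl ester needs hot hydroxide in aqueous DMSO, conditions to which aryl benzyl ethers are inert.

Step 8
Reactants: 12 2,4-bis(benzyloxy)-6-methylbenzoic acid; 9 3-(benzyloxy)-5-methoxy-2-(trimethylsilyl)phenyl trifluoromethanesulfonate
Product: 16 (2-(benzyloxy)-6-hydroxy-4-methoxyphenyl)(2,4-bis(benzyloxy)-6-methylphenyl)methanone, via caesium carboxylate 13 (not isolated), via aryne 14 (not isolated), via aryl anion ester 15 (not isolated)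
Conditions: 12 (1.5 equiv), Cs2CO3 (0.75 equiv), MeOH, rt, evaporate and dry (toluene azeotrope, vacuum); 9 (1.0 equiv), CsF (3 equiv), THF, 125 °C, sealed tube; dilute aq. HCl
Reagents that add atoms: none
Why: Fluoride attacks silicon of 9 and triflate leaves to give aryne 14; the carboxylate oxygen of 13 adds to the aryne carbon meta to the benzyloxy group, the resulting aryl anion 15 sits next to that group and attacks its own ester carbonyl through a four-membered transition state, and collapse of the adduct delivers the ortho-acyl phenoxide, protonated on work-up. The closest known reaction type is the fluoride-induced insertion of arynes into the C–O bond of carboxylic acids, an anionic Fries-like 1,3 O-to-C acyl shift that is established for 3-alkoxybenzynes; the 2,6-disubstituted acid is a harder member of the same substrate class. No ring is closed and no stereocentre is formed. Regiocontrol should come from the benzyloxy substituent beside the triple bond, whose inductive pull and the distortion it imposes place the developing negative charge on the proximal carbon, so oxygen goes distal and the acyl group proximal. The step also needs acyl transfer to outrun protonation of 15, which is why the acid is converted beforehand into its dry caesium salt and used in excess in THF with no proton source.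

Step 9
Reactants: 16 (2-(benzyloxy)-6-hydroxy-4-methoxyphenyl)(2,4-bis(benzyloxy)-6-methylphenyl)methanone
Product: 17 (6-(benzyloxy)-3-((dimethylamino)methyl)-2-hydroxy-4-methoxyphenyl)(2,4-bis(benzyloxy)-6-methylphenyl)methanone
Conditions: Me2N=CH2+ I− (1.3 equiv), K2CO3 (1.5 equiv), CH2Cl2, rt
Reagents that add atoms: N,N-dimethylmethyleneiminium iodide (Eschenmoser's salt), C[N+](C)=C.[I-]
Why: Phenolic Mannich reaction with a preformed iminium salt, in which the phenol oxygen steers the electrophile to its free ortho carbon (between C–OH and C–OMe), which is also less hindered than the para carbon flanked by OMe and OBn, in line with the ortho preference of halogenation in 2-hydroxy-4,6-dialkoxyaryl ketones.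

Step 10
Reactants: 1 5-methoxyresorcinol
Product: 18 1-methoxy-3,5-bis(methoxymethoxy)benzene
Conditions: NaH (2.5 equiv), MOMCl (2.5 equiv), THF/DMF, 0 °C to rt
Reagents that add atoms: chloromethyl methyl ether, COCCl
Why: Double O-alkylation of the sodium phenoxides should give the bis-acetal, whose two OCH2OCH3 groups later direct lithiation to the carbon between them.

Step 11
Reactants: 19 2,4-dihydroxy-6-methylbenzaldehyde
Product: 20 4-(benzyloxy)-2-hydroxy-6-methylbenzaldehyde
Conditions: BnBr (1.05 equiv), K2CO3 (1.05 equiv), acetone, rt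
Reagents that add atoms: benzyl bromide, BrCc1ccccc1
Why: The 4-OH is not tied up in the hydrogen bond to the aldehyde and is the more acidic and more nucleophilic phenol, so one equivalent of benzyl bromide should etherify it selectively (Williamson).

Step 12
Reactants: 20 4-(benzyloxy)-2-hydroxy-6-methylbenzaldehyde
Product: 21 4-(benzyloxy)-2-methoxy-6-methylbenzaldehyde
Conditions: MeI (3 equiv), K2CO3 (2 equiv), DMF, 50 °C
Reagents that add atoms: iodomethane, CI
Why: Williamson methylation of the remaining hydrogen-bonded phenol under forcing conditions (excess MeI, warm DMF).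

Step 13
Reactants: 18 1-methoxy-3,5-bis(methoxymethoxy)benzene; 21 4-(benzyloxy)-2-methoxy-6-methylbenzaldehyde
Product: 23 rac-(4-(benzyloxy)-2-methoxy-6-methylphenyl)(4-methoxy-2,6-bis(methoxymethoxy)phenyl)methanol, via aryllithium 22 (not isolated)
Conditions: n-BuLi (1.1 equiv), THF, 0 °C, 1 h; 21 (0.9 equiv), −78 °C to 0 °C; H2O
Reagents that add atoms: none
Why: Directed ortho-lithiation at the carbon flanked by both MOM ethers followed by 1,2-addition of the aryllithium to the hindered aldehyde; the carbinol stereocentre forms as a racemate and is removed in step 14.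

Step 14
Reactants: 23 rac-(4-(benzyloxy)-2-methoxy-6-methylphenyl)(4-methoxy-2,6-bis(methoxymethoxy)phenyl)methanol
Product: 24 (4-(benzyloxy)-2-methoxy-6-methylphenyl)(4-methoxy-2,6-bis(methoxymethoxy)phenyl)methanone
Conditions: Dess–Martin periodinane (1.3 equiv), pyridine (3 equiv), CH2Cl2, rt
Reagents that add atoms: none
Why: Dess–Martin oxidation of the diarylcarbinol to the tetra-ortho-substituted benzophenone, with pyridine buffering the acetic acid so that the electron-rich benzhydrol and the MOM ethers are not ionised.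

Step 15
Reactants: 24 (4-(benzyloxy)-2-methoxy-6-methylphenyl)(4-methoxy-2,6-bis(methoxymethoxy)phenyl)methanone
Product: 25 (4-(benzyloxy)-2-methoxy-6-methylphenyl)(2,6-dihydroxy-4-methoxyphenyl)methanone
Conditions: HCl (3 M aq., cat.), MeOH/THF, 50 °C
Reagents that add atoms: none
Why: Acid-catalysed transacetalisation to methanol removes both MOM groups as dimethoxymethane, while aryl benzyl and methyl ethers are stable to dilute HCl.

Step 16
Reactants: 17 (6-(benzyloxy)-3-((dimethylamino)methyl)-2-hydroxy-4-methoxyphenyl)(2,4-bis(benzyloxy)-6-methylphenyl)methanone; 25 (4-(benzyloxy)-2-methoxy-6-methylphenyl)(2,6-dihydroxy-4-methoxyphenyl)methanone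
Product: 28 (3-{[4-(benzyloxy)-3-(2,4-bis(benzyloxy)-6-methylbenzoyl)-2-hydroxy-6-methoxyphenyl]methyl}-2,6-dihydroxy-4-methoxyphenyl)(4-(benzyloxy)-2-methoxy-6-methylphenyl)methanone, via trimethylammonium iodide 26 (not isolated), via ortho-quinone methide 27 (not isolated)
Conditions: MeI (5 equiv), MeCN, rt, then evaporate; 25 (2 equiv), K2CO3 (2.5 equiv), MeCN, 50 °C
Reagents that add atoms: none
Why: N-Methylation turns the Mannich base into an ammonium salt that loses trimethylamine on deprotonation of the phenol to give ortho-quinone methide 27, and the phenoxide of 25 (in excess) adds through either of its two equivalent ring A′ carbons (Michael addition, then tautomerisation), the established way to methylene-bridged acylphloroglucinols.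

Step 17
Reactants: 28 (3-{[4-(benzyloxy)-3-(2,4-bis(benzyloxy)-6-methylbenzoyl)-2-hydroxy-6-methoxyphenyl]methyl}-2,6-dihydroxy-4-methoxyphenyl)(4-(benzyloxy)-2-methoxy-6-methylphenyl)methanone
Product: 29 (3-{[3-(2,4-dihydroxy-6-methylbenzoyl)-2,4-dihydroxy-6-methoxyphenyl]methyl}-2,6-dihydroxy-4-methoxyphenyl)(4-hydroxy-2-methoxy-6-methylphenyl)methanone
Conditions: H2 (1 atm), Pd/C (10 wt%), EtOAc/MeOH (1:1), rt
Reagents that add atoms: none
Why: Hydrogenolysis of the four aryl benzyl ethers over Pd/C at ambient pressure should leave the hydrogen-bonded, tetra-ortho-substituted diaryl ketones and the diarylmethane unreduced.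

Compound list
1 | 5-methoxyresorcinol | COc1cc(O)cc(O)c1 | starting material
2 | 5-methoxy-1,3-phenylene bis(isopropylcarbamate) | COc1cc(OC(=O)NC(C)C)cc(OC(=O)NC(C)C)c1 | intermediate
3 | 5-methoxy-1,3-phenylene bis[isopropyl(trimethylsilyl)carbamate] | COc1cc(OC(=O)N(C(C)C)[Si](C)(C)C)cc(OC(=O)N(C(C)C)[Si](C)(C)C)c1 | intermediate
4 | {2,6-bis[isopropyl(trimethylsilyl)carbamoyloxy]-4-methoxyphenyl}lithium | COc1cc(OC(=O)N(C(C)C)[Si](C)(C)C)c([Li])c(OC(=O)N(C(C)C)[Si](C)(C)C)c1 | intermediate
5 | 5-methoxy-2-(trimethylsilyl)-1,3-phenylene bis[isopropyl(trimethylsilyl)carbamate] | COc1cc(OC(=O)N(C(C)C)[Si](C)(C)C)c([Si](C)(C)C)c(OC(=O)N(C(C)C)[Si](C)(C)C)c1 | intermediate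
6 | 5-methoxy-2-(trimethylsilyl)-1,3-phenylene bis(isopropylcarbamate) | COc1cc(OC(=O)NC(C)C)c([Si](C)(C)C)c(OC(=O)NC(C)C)c1 | intermediate
7 | 5-methoxy-2-(trimethylsilyl)benzene-1,3-diol | COc1cc(O)c([Si](C)(C)C)c(O)c1 | intermediate
8 | 3-(benzyloxy)-5-methoxy-2-(trimethylsilyl)phenol | COc1cc(O)c([Si](C)(C)C)c(OCc2ccccc2)c1 | intermediate
9 | 3-(benzyloxy)-5-methoxy-2-(trimethylsilyl)phenyl trifluoromethanesulfonate | COc1cc(OCc2ccccc2)c([Si](C)(C)C)c(OS(=O)(=O)C(F)(F)F)c1 | intermediate
10 | methyl orsellinate (methyl 2,4-dihydroxy-6-methylbenzoate) | COC(=O)c1c(C)cc(O)cc1O | starting material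
11 | methyl 2,4-bis(benzyloxy)-6-methylbenzoate | COC(=O)c1c(C)cc(OCc2ccccc2)cc1OCc1ccccc1 | intermediate
12 | 2,4-bis(benzyloxy)-6-methylbenzoic acid | Cc1cc(OCc2ccccc2)cc(OCc2ccccc2)c1C(=O)O | intermediate
13 | caesium 2,4-bis(benzyloxy)-6-methylbenzoate | Cc1cc(OCc2ccccc2)cc(OCc2ccccc2)c1C(=O)[O-].[Cs+] | intermediate
14 | 3-(benzyloxy)-5-methoxybenzyne (3-(benzyloxy)-5-methoxy-1,2-didehydrobenzene) | COC1=CC#CC(OCc2ccccc2)=C1 | intermediate
15 | [2-(benzyloxy)-6-{[2,4-bis(benzyloxy)-6-methylbenzoyl]oxy}-4-methoxyphenyl]caesium | COc1cc(OCc2ccccc2)c([Cs])c(OC(=O)c2c(C)cc(OCc3ccccc3)cc2OCc2ccccc2)c1 | intermediate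
16 | (2-(benzyloxy)-6-hydroxy-4-methoxyphenyl)(2,4-bis(benzyloxy)-6-methylphenyl)methanone | COc1cc(OCc2ccccc2)c(C(=O)c2c(C)cc(OCc3ccccc3)cc2OCc2ccccc2)c(O)c1 | intermediate
17 | (6-(benzyloxy)-3-((dimethylamino)methyl)-2-hydroxy-4-methoxyphenyl)(2,4-bis(benzyloxy)-6-methylphenyl)methanone | COc1cc(OCc2ccccc2)c(C(=O)c2c(C)cc(OCc3ccccc3)cc2OCc2ccccc2)c(O)c1CN(C)C | intermediate
18 | 1-methoxy-3,5-bis(methoxymethoxy)benzene | COCOc1cc(OC)cc(OCOC)c1 | intermediate
19 | 2,4-dihydroxy-6-methylbenzaldehyde | Cc1cc(O)cc(O)c1C=O | starting material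
20 | 4-(benzyloxy)-2-hydroxy-6-methylbenzaldehyde | Cc1cc(OCc2ccccc2)cc(O)c1C=O | intermediate
21 | 4-(benzyloxy)-2-methoxy-6-methylbenzaldehyde | COc1cc(OCc2ccccc2)cc(C)c1C=O | intermediate
22 | [4-methoxy-2,6-bis(methoxymethoxy)phenyl]lithium | COCOc1cc(OC)cc(OCOC)c1[Li] | intermediate
23 | rac-(4-(benzyloxy)-2-methoxy-6-methylphenyl)(4-methoxy-2,6-bis(methoxymethoxy)phenyl)methanol | COCOc1cc(OC)cc(OCOC)c1C(O)c1c(C)cc(OCc2ccccc2)cc1OC | intermediate
24 | (4-(benzyloxy)-2-methoxy-6-methylphenyl)(4-methoxy-2,6-bis(methoxymethoxy)phenyl)methanone | COCOc1cc(OC)cc(OCOC)c1C(=O)c1c(C)cc(OCc2ccccc2)cc1OC | intermediate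
25 | (4-(benzyloxy)-2-methoxy-6-methylphenyl)(2,6-dihydroxy-4-methoxyphenyl)methanone | COc1cc(O)c(C(=O)c2c(C)cc(OCc3ccccc3)cc2OC)c(O)c1 | intermediate
26 | 1-[4-(benzyloxy)-3-(2,4-bis(benzyloxy)-6-methylbenzoyl)-2-hydroxy-6-methoxyphenyl]-N,N,N-trimethylmethanaminium iodide | COc1cc(OCc2ccccc2)c(C(=O)c2c(C)cc(OCc3ccccc3)cc2OCc2ccccc2)c(O)c1C[N+](C)(C)C.[I-] | intermediate
27 | 3-(benzyloxy)-2-(2,4-bis(benzyloxy)-6-methylbenzoyl)-5-methoxy-6-methylidenecyclohexa-2,4-dien-1-one | C=C1C(OC)=CC(OCc2ccccc2)=C(C(=O)c2c(C)cc(OCc3ccccc3)cc2OCc2ccccc2)C1=O | intermediate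
28 | (3-{[4-(benzyloxy)-3-(2,4-bis(benzyloxy)-6-methylbenzoyl)-2-hydroxy-6-methoxyphenyl]methyl}-2,6-dihydroxy-4-methoxyphenyl)(4-(benzyloxy)-2-methoxy-6-methylphenyl)methanone | COc1cc(OCc2ccccc2)c(C(=O)c2c(C)cc(OCc3ccccc3)cc2OCc2ccccc2)c(O)c1Cc1c(OC)cc(O)c(C(=O)c2c(C)cc(OCc3ccccc3)cc2OC)c1O | intermediate
29 | (3-{[3-(2,4-dihydroxy-6-methylbenzoyl)-2,4-dihydroxy-6-methoxyphenyl]methyl}-2,6-dihydroxy-4-methoxyphenyl)(4-hydroxy-2-methoxy-6-methylphenyl)methanone (CNP0596095.0) | COc1cc(O)c(C(=O)c2c(C)cc(O)cc2O)c(O)c1Cc1c(OC)cc(O)c(C(=O)c2c(C)cc(O)cc2OC)c1O | target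

Total step count: 17.
Longest linear sequence: 9 steps (steps 1, 2, 3, 4, 5, 8, 9, 16, 17; 1 → 2 → 6 → 7 → 8 → 9 → 16 → 17 → 28 → 29).

Steps most likely to fail

1. Step 8 (key step). The aryl anion may be quenched before it reaches the doubly ortho-substituted carbonyl, either by stray protons or by intramolecular proton transfer from the ortho-methyl or a benzylic OCH2. The reaction would then stop at O-arylation. The product phenoxide may also be arylated by surplus aryne. The fallback replaces aryne insertion by classical carbonyl chemistry; it sets out from acid 12 and bis-acetal 18 and returns to the route at 16. Acid 12 with (COCl)2 and catalytic DMF in CH2Cl2 should give 2,4-bis(benzyloxy)-6-methylbenzoyl chloride F1. Aryllithium 22 (from 18, n-BuLi, THF, 0 °C) is acylated by F1 at −78 °C to (2,4-bis(benzyloxy)-6-methylphenyl)(4-methoxy-2,6-bis(methoxymethoxy)phenyl)methanone F2, whose hindered carbonyl resists a second addition. HCl in MeOH/THF removes both acetals to give (2,4-bis(benzyloxy)-6-methylphenyl)(2,6-dihydroxy-4-methoxyphenyl)methanone F3. One equivalent of BnBr with K2CO3 in acetone then benzylates one of the two equivalent phenols, the other staying locked in the hydrogen bond to the carbonyl, to give 16.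

2. Step 16. Under the basic conditions ring A′ may be alkylated a second time at its remaining free carbon, oxygen may be alkylated instead of carbon, or quinone methide 27 may be captured by the phenoxide of its own precursor. The fallback uses acid-mediated Friedel–Crafts benzylation in place of the base-triggered quinone methide addition; it sets out from 16 and returns at 28. MgCl2, Et3N and paraformaldehyde in MeCN at reflux should formylate 16 only ortho to the phenol (through the magnesium phenoxide) to give 4-(benzyloxy)-3-(2,4-bis(benzyloxy)-6-methylbenzoyl)-2-hydroxy-6-methoxybenzaldehyde F4. NaBH4 in THF/MeOH at 0 °C reduces the aldehyde but not the hindered diaryl ketone, giving (6-(benzyloxy)-2-hydroxy-3-(hydroxymethyl)-4-methoxyphenyl)(2,4-bis(benzyloxy)-6-methylphenyl)methanone F5. With 25 (2 equiv) and catalytic camphorsulfonic acid in CH2Cl2 at rt, the electron-rich benzylic alcohol ionises and alkylates neutral 25 to give 28. This detour also replaces step 9 and fixes the position ortho to the phenol independently of the Mannich regioselectivity.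

3. Step 2. Metalation may occur at a carbon between one carbamate and the methoxy group, or the aryllithium may undergo a 1,3 O-to-C carbamoyl shift before silylation. The fallback uses acetal-directed lithiation with non-protic acetal removal; it sets out from 18 and returns at 7. Compound 18 is lithiated to 22 (n-BuLi, THF, 0 °C) and quenched with TMSCl to give [4-methoxy-2,6-bis(methoxymethoxy)phenyl]trimethylsilane F6. TMSOTf and 2,2′-bipyridyl in MeCN should convert both aryl MOM ethers into trimethylsilyl ethers without protic acid, giving [5-methoxy-2-(trimethylsilyl)-1,3-phenylene]bis(oxy)bis(trimethylsilane) F7. Water then hydrolyses the O–Si bonds to diol 7.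

Further compounds
F1 | step 8 | 2,4-bis(benzyloxy)-6-methylbenzoyl chloride | Cc1cc(OCc2ccccc2)cc(OCc2ccccc2)c1C(Cl)=O
F2 | step 8 | (2,4-bis(benzyloxy)-6-methylphenyl)(4-methoxy-2,6-bis(methoxymethoxy)phenyl)methanone | COCOc1cc(OC)cc(OCOC)c1C(=O)c1c(C)cc(OCc2ccccc2)cc1OCc1ccccc1
F3 | step 8 | (2,4-bis(benzyloxy)-6-methylphenyl)(2,6-dihydroxy-4-methoxyphenyl)methanone | COc1cc(O)c(C(=O)c2c(C)cc(OCc3ccccc3)cc2OCc2ccccc2)c(O)c1
F4 | step 16 | 4-(benzyloxy)-3-(2,4-bis(benzyloxy)-6-methylbenzoyl)-2-hydroxy-6-methoxybenzaldehyde | COc1cc(OCc2ccccc2)c(C(=O)c2c(C)cc(OCc3ccccc3)cc2OCc2ccccc2)c(O)c1C=O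
F5 | step 16 | (6-(benzyloxy)-2-hydroxy-3-(hydroxymethyl)-4-methoxyphenyl)(2,4-bis(benzyloxy)-6-methylphenyl)methanone | COc1cc(OCc2ccccc2)c(C(=O)c2c(C)cc(OCc3ccccc3)cc2OCc2ccccc2)c(O)c1CO
F6 | step 2 | [4-methoxy-2,6-bis(methoxymethoxy)phenyl]trimethylsilane | COCOc1cc(OC)cc(OCOC)c1[Si](C)(C)C
F7 | step 2 | [5-methoxy-2-(trimethylsilyl)-1,3-phenylene]bis(oxy)bis(trimethylsilane) | COc1cc(O[Si](C)(C)C)c([Si](C)(C)C)c(O[Si](C)(C)C)c1
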